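## Analysis of the target

Target 11 is a linear diarylheptanoid. It has an unbranched chain C1–C7 with ring A (4-hydroxy-3,5-dimethoxyphenyl) on C1, a ketone at C3 and ring B (3,4-dihydroxyphenyl) on C7. There is no stereocenter and no ring besides the two arenes, so the task is one of connectivity, chemoselectivity and step economy. The ketone sits unsymmetrically: C2 and C4 are both unbranched α-methylenes of nearly equal acidity, and C5, C6 and C7 carry no function on which a polar bond formation could lean. The sensitive groups are three:
- the catechol of ring B, which air oxidises to the o-quinone, fastest as its anion;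
- the para-alkylated 2,6-dimethoxyphenol of ring A, which is oxidised towards a quinone methide;
- the enolisable ketone.

The synthesis is laborious rather than difficult, because the usual plans stitch the chain from four or five small pieces and spend most steps on homologation, redox adjustment and three phenol protections. The plan rests on the run of five atoms C3(=O)–C4–C5–C6–C7 that ends at the ipso carbon of ring B. The carbonyl carbon and the aryl-bearing carbon stand in a 1,5 relation, which is exactly what remains when the C3–C7 bond of a 1-substituted cyclopentan-1-ol is broken and C7 is arylated. With C1 and C2 added, all seven chain atoms are the carbon skeleton of a 1-ethynylcyclopentanol, so the chain can be bought folded up and need not be assembled. A second feature is used as well: once its phenol is acylated, ring A is a 1,3-dimethoxyarene held two methylenes from C3, and it can act as a built-in redox antenna for an O–H group at C3.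

## Retrosynthetic reasoning

**11 ⇒ 10.** Only the three O–acyl bonds are cut.
- Acetates come off without a reductant or a Lewis acid.
- They also set the electronics of the key step. As its diacetate, ring B is too electron-poor to be oxidised, and its C–Br precursor bond adds readily to nickel.
- As its monoacetate, ring A remains a dimethoxyarene that can still be oxidised.
- The forward reaction has to free a catechol without letting it oxidise.

**10 ⇒ 5 + 7 (key disconnection).** The bond C7–C(ipso, ring B) is cut and, in the same retrosynthetic move, the bond C3–C7 is reconnected. The open keto chain thus folds back into the tertiary cyclopentanol 5.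
- The cut is placed at C7 because this carbon has no neighbouring function, so no polar synthon exists for it.
- A radical at C7 is uniquely available from an oxygen radical at C3, because the two atoms are 1,5-related.
- The gain is large. One operation makes the ketone, releases the tetramethylene C4–C7 and attaches ring B.
- The position of the carbonyl at C3 is fixed by the skeleton of a symmetrical ring and not by enolate regioselectivity.
- The forward reaction has three tasks: make an alkoxy radical from the tertiary alcohol 5, break a ring bond rather than the exocyclic C2–C3 bond, and pass the C7 radical to an aryl nickel species derived from 7.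
- In one sentence: ring-opening arylation of cyclopentanol 5 by aryl bromide 7.

**5 ⇒ 4 ⇒ 2 + 3.** After the two hydrogenated carbons C1 and C2 are raised to an alkyne (4), the bond C1–C(ipso, ring A) is cut.
- This is an sp–sp2 coupling between aryl bromide 2 and the commercial terminal alkyne 3, which already holds all seven chain carbons and the oxygen of C3.
- A cut at C2–C3 (a 2-arylethyl metal added to a five-membered ring ketone) was not chosen. It would need a homologated arylethyl halide of several steps and a phenol protecting group that survives a Grignard reagent but gives the wrong electronics for the key step.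

**2 ⇒ 1 and 7 ⇒ 6.** Only O–acyl bonds are cut. Both bromophenols 1 and 6 are commercial, so the halogen positions, and with them the substitution patterns of rings A and B, are bought.

## Alternatives that were turned down

**Alternative 1:** the textbook cut at C4–C5.
- Forward key step: aldol condensation of methyl ketone A1 with aldehyde A2 gives enone A3. Hydrogenation with hydrogenolysis of the benzyl ethers then leads to 11.
- Regiochemistry: A1 enolises on both sides of its carbonyl group and A2 is itself enolisable. A preformed kinetic enolate and a separate dehydration are therefore needed.
- Step economy: both halves must first be built. A1 needs condensation and reduction. A2 needs two-carbon homologation, reduction and redox adjustment. The route would run to about nine steps.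
- Simplification: the key step forms one bond next to an existing carbonyl group and simplifies the problem little.

**Alternative 2:** a simultaneous cut at C2–C3 and C3–C4, with the carbonyl carbon delivered as a one-carbon unit from the gas phase.
- Forward key step: hydroboration of butenylarene A5 gives borane A6. A light-assisted, palladium-catalysed carbonylative alkyl–alkyl Suzuki coupling with iodide A4 then gives A7, which is debenzylated.
- This is a true three-component assembly around C3.
- Mechanism: A4 is a 2-arylethyl iodide. At the halide, radical and alkylpalladium stages, loss of a benzylic β-hydrogen towards conjugation with electron-rich ring A competes. Acyl formation must also outrun direct alkyl–alkyl coupling.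
- Step economy: A4 and A5 each need several steps of homologation and protection, so the precursors cost more than the key step wins.

**Alternative 3:** a cut at C5–C6, in the middle of the unfunctionalised tetramethylene, so that both halves become carboxylic acids (keto acid A8 and acid A9).
- Forward key step: electrochemical. Either a mixed Kolbe electrolysis of A8 and A9, or the nickel-electrocatalysed doubly decarboxylative coupling of the N-hydroxyphthalimide esters A10 and A11, which gives 10.
- Anodic version: both arenes are oxidised at potentials well below carboxylate discharge, so the rings would be consumed at the anode.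
- Reductive version: both radicals are unhindered primary alkyl radicals of the same polarity. Nothing in the structure lets nickel tell them apart, and a statistical distribution over cross product and two homodimers can only be skewed by wasting one partner.
- Step economy: A8 needs condensation, hydrogenation and acetylation, and two activation steps follow. The route is longer, and its key step makes one bond and no ketone.

Key step: step 5

Remark on the chemistry: the chain is numbered C1 (bonded to ring A) to C7 (bonded to ring B) throughout, also in the folded precursors. Compounds 1, 3 and 6 are taken as commercially available.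

## Steps

Step 1
Reactants: 1 4-bromo-2,6-dimethoxyphenol
Product: 2 4-bromo-2,6-dimethoxyphenyl acetate
Conditions: Ac2O (1.5 equiv), pyridine, DMAP (5 mol %), CH2Cl2, 0 °C to rt
Reagents that add atoms: acetic anhydride, CC(=O)OC(C)=O
Why: DMAP-catalysed O-acylation, which also works on a phenol flanked by two methoxy groups. The acetate removes the phenolic O–H, which would be the first site of oxidation in step 5, and lowers the electron density at the C–Br carbon for step 2.

Step 2
Reactants: 2 4-bromo-2,6-dimethoxyphenyl acetate; 3 1-ethynylcyclopentan-1-ol
Product: 4 4-[(1-hydroxycyclopentyl)ethynyl]-2,6-dimethoxyphenyl acetate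
Conditions: PdCl2(PPh3)2 (2 mol %), CuI (4 mol %), Et3N (3 equiv), degassed THF, 60 °C
Reagents that add atoms: none
Why: Sonogashira coupling. The C–Br bond lies para to the acetoxy group and meta to both methoxy groups, so oxidative addition to zerovalent palladium is not retarded. A tertiary amine base leaves the aryl acetate and the tertiary carbinol untouched.

Step 3
Reactants: 4 4-[(1-hydroxycyclopentyl)ethynyl]-2,6-dimethoxyphenyl acetate
Product: 5 4-[2-(1-hydroxycyclopentyl)ethyl]-2,6-dimethoxyphenyl acetate
Conditions: H2 (1 atm), 10% Pd/C, EtOAc, rt
Reagents that add atoms: none
Why: Heterogeneous catalytic hydrogenation of the alkyne to the saturated C1–C2 unit. A neutral aprotic solvent keeps the tertiary C3–O bond from ionising or being hydrogenolysed, and the acetate and arene are inert.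

Step 4
Reactants: 6 4-bromobenzene-1,2-diol
Product: 7 4-bromo-1,2-phenylene diacetate
Conditions: Ac2O (3 equiv), pyridine, DMAP (5 mol %), CH2Cl2, 0 °C to rt
Reagents that add atoms: acetic anhydride, CC(=O)OC(C)=O
Why: DMAP-catalysed O-acylation of both catechol hydroxyl groups. The two acetates stop air oxidation, lift the oxidation potential of ring B out of reach of the photocatalyst of step 5 and activate the C–Br bond towards nickel.

Step 5
Reactants: 5 4-[2-(1-hydroxycyclopentyl)ethyl]-2,6-dimethoxyphenyl acetate; 7 4-bromo-1,2-phenylene diacetate
Product: 10 4-[7-(4-acetoxy-3,5-dimethoxyphenyl)-5-oxoheptyl]-1,2-phenylene diacetate, via alkoxy radical 8 (not isolated), via ring-opened C7 radical 9 (not isolated)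
Conditions: 9-mesityl-10-methylacridinium perchlorate (3 mol %), NiBr2(MeOCH2CH2OMe) (10 mol %), 4,4'-di-tert-butyl-2,2'-bipyridine (12 mol %), 2,4,6-collidine (2 equiv), 7 (1.5 equiv), degassed PhCF3/MeCN, 450 nm LED, 25 °C
Reagents that add atoms: none
Why: Proposed new method: the excited acridinium salt oxidises ring A of 5, the only arene within its reach because ring B is carried as the electron-poor diacetate, and the hole is filled by the electron of the tertiary O–H bond while its proton passes to hydrogen-bonded collidine (intramolecular proton-coupled electron transfer), which gives alkoxy radical 8. β-Scission of the C3–C7 ring bond of 8 forms the C3 ketone and the primary C7 radical 9. Zerovalent nickel adds oxidatively to the C–Br bond of 7, the divalent aryl nickel bromide traps 9, reductive elimination from trivalent nickel forms the C7–aryl bond of 10, and electron transfer from the reduced photocatalyst to nickel closes both cycles, so that the reaction is redox-neutral and only HBr passes to collidine. The closest known reaction type is the photoredox/nickel ring-opening arylation of 1-arylcycloalkanols (five-membered rings included) with aryl bromides under an acridinium/collidine/bipyridine-nickel system; new here is the substrate class, a dialkyl carbinol whose arene antenna is held two methylene groups (C1, C2) away from the carbinol carbon C3 instead of on it. The extension is reasonable because the C1–C2 tether lets the hydroxyl group fold over ring A, because the pair ring A radical cation/collidine has an estimated effective bond strength close to that of a tertiary O–H bond, and because the very fast opening of 1-alkylcyclopentyloxyl radicals can drain even an uphill pre-equilibrium. No ring is closed (the cyclopentane is opened) and no stereocenter is formed. The step needs ring scission over exocyclic scission: all three β-bonds would give primary radicals, but only the two ring bonds release the strain of the cyclopentane, and these two are equivalent by symmetry, so that a single ketone with the carbonyl group at C3 can result. It also needs coupling at C–Br only, which the inertness of aryl acetate C–O bonds towards bipyridine nickel at room temperature secures.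

Step 6
Reactants: 10 4-[7-(4-acetoxy-3,5-dimethoxyphenyl)-5-oxoheptyl]-1,2-phenylene diacetate
Product: 11 7-(3,4-dihydroxyphenyl)-1-(4-hydroxy-3,5-dimethoxyphenyl)heptan-3-one
Conditions: HCl (1.25 M in MeOH), degassed MeOH, Ar, 40 °C; then H2O
Reagents that add atoms: none
Why: Acid-catalysed transesterification (methanolysis) of the three aryl acetates. The acidic medium keeps the liberated catechol protonated and therefore slow to oxidise, and any dimethyl ketal formed at C3 is hydrolysed in the aqueous work-up.

## Compound list

1 | 4-bromo-2,6-dimethoxyphenol | COc1cc(Br)cc(OC)c1O | starting material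
2 | 4-bromo-2,6-dimethoxyphenyl acetate | COc1cc(Br)cc(OC)c1OC(C)=O | intermediate
3 | 1-ethynylcyclopentan-1-ol | C#CC1(O)CCCC1 | starting material
4 | 4-[(1-hydroxycyclopentyl)ethynyl]-2,6-dimethoxyphenyl acetate | COc1cc(C#CC2(O)CCCC2)cc(OC)c1OC(C)=O | intermediate
5 | 4-[2-(1-hydroxycyclopentyl)ethyl]-2,6-dimethoxyphenyl acetate | COc1cc(CCC2(O)CCCC2)cc(OC)c1OC(C)=O | intermediate
6 | 4-bromobenzene-1,2-diol | Oc1ccc(Br)cc1O | starting material
7 | 4-bromo-1,2-phenylene diacetate | CC(=O)Oc1ccc(Br)cc1OC(C)=O | intermediate
8 | 1-[2-(4-acetoxy-3,5-dimethoxyphenyl)ethyl]cyclopentyloxyl radical | COc1cc(CCC2([O])CCCC2)cc(OC)c1OC(C)=O | intermediate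
9 | 7-(4-acetoxy-3,5-dimethoxyphenyl)-5-oxoheptyl radical | [CH2]CCCC(=O)CCc1cc(OC)c(OC(C)=O)c(OC)c1 | intermediate
10 | 4-[7-(4-acetoxy-3,5-dimethoxyphenyl)-5-oxoheptyl]-1,2-phenylene diacetate | COc1cc(CCC(=O)CCCCc2ccc(OC(C)=O)c(OC(C)=O)c2)cc(OC)c1OC(C)=O | intermediate
11 | 7-(3,4-dihydroxyphenyl)-1-(4-hydroxy-3,5-dimethoxyphenyl)heptan-3-one | COc1cc(CCC(=O)CCCCc2ccc(O)c(O)c2)cc(OC)c1O | target

## Step count and least certain steps

Total step count: 6. Longest linear sequence: 5 (steps 1, 2, 3, 5, 6); step 4 is the single step of the second branch.

**Step 5 (key step, bears the label "Proposed new method:").**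
- The most likely failure lies in the distance between antenna and hydroxyl group. The ring A radical cation may lose a benzylic proton from C1 to collidine, or simply take its electron back, before the long-range proton-coupled electron transfer occurs. Either the alcohol would then stay unchanged, or radical chemistry would start at C1.
- A second failure mode is hydrogen abstraction by the C7 radical before nickel captures it. That would amount to a mere isomerisation of the cyclopentanol to the unarylated ketone.
- Making the alkoxy radical by ligand-to-metal charge transfer in a tetravalent cerium alkoxide (CeCl3, Bu4NCl, 400 nm) would be tried first, but that is only a change of conditions.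
- The fallback uses known chemistry. It keeps the C7–aryl bond but gives up the ring opening, and it sets out from aryl bromide 7 and comes back to the route at 10. Bought 4-hydroxy-3,5-dimethoxybenzaldehyde F1 and bought 6-chlorohexan-2-one F2 are condensed at the methyl group of F2 (Claisen–Schmidt condensation, pyrrolidine/AcOH) to (E)-7-chloro-1-(4-hydroxy-3,5-dimethoxyphenyl)hept-1-en-3-one F3. Hydrogenation (H2, Pd/C, EtOAc) gives 7-chloro-1-(4-hydroxy-3,5-dimethoxyphenyl)heptan-3-one F4. Acetylation (Ac2O, pyridine) gives 4-(7-chloro-3-oxoheptyl)-2,6-dimethoxyphenyl acetate F5. A nickel-catalysed reductive cross-electrophile coupling of F5 with 7 (NiBr2(MeOCH2CH2OMe), 4,4'-di-tert-butyl-2,2'-bipyridine, NaI, Zn, DMA, 60 °C) then gives 10.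
- The same C7 radical is formed there from a carbon–halogen bond, so no O–H activation is needed.

**Step 2.**
- Copper-mediated oxidative homocoupling of alkyne 3 (Glaser coupling) may consume the alkyne while the aryl bromide turns over slowly.
- Prolonged heating with amine may start to strip the acetate.
- The fallback replaces the alkyne coupling by an alkene arylation. It sets out from 2 (and 3) and comes back at 5. Semi-hydrogenation of 3 (H2, Pd/CaCO3 poisoned with Pb(OAc)2, quinoline) gives 1-vinylcyclopentan-1-ol F6. A Heck reaction of 2 with F6 (Pd(OAc)2, P(o-tol)3, Et3N, DMF, 90 °C) gives 4-[(E)-2-(1-hydroxycyclopentyl)ethenyl]-2,6-dimethoxyphenyl acetate F7. The tertiary carbinol of F7 cannot isomerise to a carbonyl compound. Hydrogenation as in step 3 gives 5.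

**Step 3.**
- At the half-reduced stage the substrate is a styrenyl tertiary allylic alcohol. Hydrogenolysis of its C3–O bond on palladium, or ionisation by traces of acid on the catalyst, would delete the oxygen on which the key step depends.
- The fallback leaves surface catalysis for a concerted, metal-free hydrogen transfer. It sets out from 4 and comes back at 5. Diimide, generated from 2-nitrobenzenesulfonohydrazide and Et3N in THF at rt and used in excess, saturates the alkyne and cannot cleave a C–O bond. No new compound is made (F0).

**Step 6.**
- The acetate on ring A is flanked by two methoxy groups and may solvolyse slowly.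
- Longer or hotter acid treatment invites acid-catalysed attack of the activated ortho position of ring A on the protonated C3 ketone.
- Any air admitted during work-up starts oxidation of the catechol.
- The fallback treats the aryl acetates as active esters and cleaves them by aminolysis instead of acid catalysis. It sets out from 10 and comes back at 11. Pyrrolidine (6 equiv) in degassed MeCN at 0 °C to rt under Ar is followed by a quench into cold dilute aqueous HCl that holds a little ascorbic acid. No new compound is made (F0).

## Further compounds

F1 | step 5 | 4-hydroxy-3,5-dimethoxybenzaldehyde | COc1cc(C=O)cc(OC)c1O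
F2 | step 5 | 6-chlorohexan-2-one | CC(=O)CCCCCl
F3 | step 5 | (E)-7-chloro-1-(4-hydroxy-3,5-dimethoxyphenyl)hept-1-en-3-one | COc1cc(/C=C/C(=O)CCCCCl)cc(OC)c1O
F4 | step 5 | 7-chloro-1-(4-hydroxy-3,5-dimethoxyphenyl)heptan-3-one | COc1cc(CCC(=O)CCCCCl)cc(OC)c1O
F5 | step 5 | 4-(7-chloro-3-oxoheptyl)-2,6-dimethoxyphenyl acetate | COc1cc(CCC(=O)CCCCCl)cc(OC)c1OC(C)=O
F6 | step 2 | 1-vinylcyclopentan-1-ol | C=CC1(O)CCCC1
F7 | step 2 | 4-[(E)-2-(1-hydroxycyclopentyl)ethenyl]-2,6-dimethoxyphenyl acetate | COc1cc(/C=C/C2(O)CCCC2)cc(OC)c1OC(C)=O
F0 | step 3 | none | none
F0 | step 6 | none | none
A1 | alternative 1 | 4-[4-(benzyloxy)-3,5-dimethoxyphenyl]butan-2-one | CC(=O)CCc1cc(OC)c(OCc2ccccc2)c(OC)c1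
A2 | alternative 1 | 3-[3,4-bis(benzyloxy)phenyl]propanal | O=CCCc1ccc(OCc2ccccc2)c(OCc2ccccc2)c1
A3 | alternative 1 | (E)-7-[3,4-bis(benzyloxy)phenyl]-1-[4-(benzyloxy)-3,5-dimethoxyphenyl]hept-4-en-3-one | COc1cc(CCC(=O)/C=C/CCc2ccc(OCc3ccccc3)c(OCc3ccccc3)c2)cc(OC)c1OCc1ccccc1
A4 | alternative 2 | 2-(benzyloxy)-5-(2-iodoethyl)-1,3-dimethoxybenzene | COc1cc(CCI)cc(OC)c1OCc1ccccc1
A5 | alternative 2 | 1,2-bis(benzyloxy)-4-(but-3-en-1-yl)benzene | C=CCCc1ccc(OCc2ccccc2)c(OCc2ccccc2)c1
A6 | alternative 2 | 9-{4-[3,4-bis(benzyloxy)phenyl]butyl}-9-borabicyclo[3.3.1]nonane | C(CCB1C2CCCC1CCC2)Cc1ccc(OCc2ccccc2)c(OCc2ccccc2)c1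
A7 | alternative 2 | 7-[3,4-bis(benzyloxy)phenyl]-1-[4-(benzyloxy)-3,5-dimethoxyphenyl]heptan-3-one | COc1cc(CCC(=O)CCCCc2ccc(OCc3ccccc3)c(OCc3ccccc3)c2)cc(OC)c1OCc1ccccc1
A8 | alternative 3 | 6-(4-acetoxy-3,5-dimethoxyphenyl)-4-oxohexanoic acid | COc1cc(CCC(=O)CCC(=O)O)cc(OC)c1OC(C)=O
A9 | alternative 3 | 3-(3,4-diacetoxyphenyl)propanoic acid | CC(=O)Oc1ccc(CCC(=O)O)cc1OC(C)=O
A10 | alternative 3 | 1,3-dioxoisoindolin-2-yl 6-(4-acetoxy-3,5-dimethoxyphenyl)-4-oxohexanoate | COc1cc(CCC(=O)CCC(=O)ON2C(=O)c3ccccc3C2=O)cc(OC)c1OC(C)=O
A11 | alternative 3 | 1,3-dioxoisoindolin-2-yl 3-(3,4-diacetoxyphenyl)propanoate | CC(=O)Oc1ccc(CCC(=O)ON2C(=O)c3ccccc3C2=O)cc1OC(C)=O
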